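**Plan**
- Retrosynthesis first removes the three aryl MOM ethers and the side-chain silyl ether, then the hydrogens at C2 and C3, which leads back to a planar flavone.
- The flavone is cut at C4a–C4, C4–C3 and O1–C2. The C4 carbonyl lies between C4a of ring A and C3, and O1 sits on the neighbouring ring A carbon C8a, so C4 can enter as carbon monoxide between an ortho-iodophenol (ring A) and a terminal arylacetylene (ring B plus C2 and C3).
- The arylacetylene is cut at C3′–C1″ (arylcopper plus allylic bromide) and at C1′–alkyne (Sonogashira coupling). The side chain comes from geranyl acetate by hydration of its distal alkene.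
- Forward: ring A iodophenol (2 steps), side-chain bromide (4 steps), ring B alkyne (4 steps, alkyne first, chain second). Ring C is closed last around CO, then reduced and deprotected.
- Stereochemistry: C2 (S) comes from a ligand-controlled copper hydride conjugate reduction of the flavone. The E alkene is carried unchanged from geranyl acetate.

Key step: step 11

Remark: the descriptor in the target string corresponds to 2S. The tertiary alcohol is carried as its triethylsilyl ether so that no acidic proton meets the aryl metal or the silane. The enantiomer of the bisphosphine in step 12 is the one whose copper hydride adds to the Re face of C2, and this assignment is to be fixed against the racemate in a trial run.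

**Ring A**

Step 1
Reactants: 1 phloroglucinol (benzene-1,3,5-triol)
Product: 2 3,5-bis(methoxymethoxy)phenol
Conditions: MOMCl (2.0 equiv), i-Pr2NEt, DMF, 0 °C → rt
Reagents that add atoms: chloromethyl methyl ether, COCCl
Why: Williamson-type O-alkylation of the phenoxide, in which two equivalents of MOMCl should make the bis-ether the main member of a statistical mixture that is separable by chromatography, the mono-ether being resubmitted.

Step 2
Reactants: 2 3,5-bis(methoxymethoxy)phenol
Product: 3 2-iodo-3,5-bis(methoxymethoxy)phenol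
Conditions: NIS (1.0 equiv), CH2Cl2, −40 → 0 °C
Reagents that add atoms: N-iodosuccinimide, O=C1CCC(=O)N1I
Why: Electrophilic aromatic iodination, in which the two equivalent carbons ortho to the free hydroxyl should be favoured over C4 (flanked by two MOM ethers) by statistics, by hydrogen-bonded delivery of iodine and by the smaller size of OH, any 4-iodide being removed by chromatography.

**Side chain**

Step 3
Reactants: 4 geranyl acetate, (2E)-3,7-dimethylocta-2,6-dienyl acetate
Product: 5 (2E)-7-hydroxy-3,7-dimethyloct-2-enyl acetate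
Conditions: Co(acac)2 (20 mol %), PhSiH3, O2 (1 atm), THF, rt
Reagents that add atoms: dioxygen, O=O
Why: Mukaiyama hydration, in which cobalt hydride transfers a hydrogen atom to C6 of the electron-richer distal alkene and the tertiary C7 radical is trapped by O2 and reduced to the alcohol, while the C2=C3 alkene, deactivated by the allylic acetate, should stay untouched and E.

Step 4
Reactants: 5 (2E)-7-hydroxy-3,7-dimethyloct-2-enyl acetate
Product: 6 (2E)-3,7-dimethyl-7-(triethylsilyloxy)oct-2-enyl acetate
Conditions: TESOTf, 2,6-lutidine, CH2Cl2, −78 → 0 °C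
Reagents that add atoms: triethylsilyl trifluoromethanesulfonate, CC[Si](CC)(CC)OS(=O)(=O)C(F)(F)F
Why: Silylation of a hindered tertiary alcohol with a silyl triflate and 2,6-lutidine, which removes the only acidic proton that would quench the aryl metal of step 9 or consume silane in step 12.

Step 5
Reactants: 6 (2E)-3,7-dimethyl-7-(triethylsilyloxy)oct-2-enyl acetate
Product: 7 (2E)-3,7-dimethyl-7-(triethylsilyloxy)oct-2-en-1-ol
Conditions: K2CO3 (cat.), MeOH, rt
Reagents that add atoms: none
Why: Base-catalysed transesterification of the acetate with methanol, to which a tertiary triethylsilyl ether is stable.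

Step 6
Reactants: 7 (2E)-3,7-dimethyl-7-(triethylsilyloxy)oct-2-en-1-ol
Product: 8 (2E)-1-bromo-3,7-dimethyl-7-(triethylsilyloxy)oct-2-ene
Conditions: CBr4, PPh3, CH2Cl2, 0 °C
Reagents that add atoms: carbon tetrabromide, BrC(Br)(Br)Br
Why: Appel reaction, in which bromide displaces the alkoxyphosphonium group by SN2 at the primary allylic carbon under neutral conditions, so that neither allylic transposition, E/Z isomerisation nor loss of the silyl ether is expected.

**Ring B alkyne**

Step 7
Reactants: 9 2-bromo-4-iodophenol
Product: 10 2-bromo-4-iodo-1-(methoxymethoxy)benzene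
Conditions: MOMCl, i-Pr2NEt, CH2Cl2, 0 °C → rt
Reagents that add atoms: chloromethyl methyl ether, COCCl
Why: Williamson-type O-alkylation of the phenol, giving the same protecting group as on ring A and an ether oxygen that later holds the ortho aryllithium by chelation.

Step 8
Reactants: 10 2-bromo-4-iodo-1-(methoxymethoxy)benzene; 11 trimethylsilylacetylene
Product: 12 {[3-bromo-4-(methoxymethoxy)phenyl]ethynyl}trimethylsilane
Conditions: PdCl2(PPh3)2 (2 mol %), CuI (4 mol %), Et3N, THF, rt
Reagents that add atoms: none
Why: Sonogashira coupling, in which zerovalent palladium inserts into the carbon–iodine bond far faster than into the carbon–bromine bond at rt, so that only the position para to oxygen should be alkynylated and the bromide is kept for step 9.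

Step 9
Reactants: 12 {[3-bromo-4-(methoxymethoxy)phenyl]ethynyl}trimethylsilane; 8 (2E)-1-bromo-3,7-dimethyl-7-(triethylsilyloxy)oct-2-ene
Product: 15 {[3-[(2E)-3,7-dimethyl-7-(triethylsilyloxy)oct-2-enyl]-4-(methoxymethoxy)phenyl]ethynyl}trimethylsilane, via aryllithium 13 (not isolated), via arylcopper 14 (not isolated)
Conditions: n-BuLi, THF, −78 °C; CuBr·SMe2, −78 → −40 °C; 8, −40 °C → rt
Reagents that add atoms: none
Why: Bromine–lithium exchange gives an aryllithium held by the ortho MOM oxygen, transmetalation gives the arylcopper, and its allylic substitution at the unhindered α-carbon of the primary bromide (SN2, not SN2′ at the fully substituted γ-carbon) should form C3′–C1″ with the E alkene intact, the silylalkyne and silyl ether being inert at low temperature.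

Step 10
Reactants: 15 {[3-[(2E)-3,7-dimethyl-7-(triethylsilyloxy)oct-2-enyl]-4-(methoxymethoxy)phenyl]ethynyl}trimethylsilane
Product: 16 4-ethynyl-2-[(2E)-3,7-dimethyl-7-(triethylsilyloxy)oct-2-enyl]-1-(methoxymethoxy)benzene
Conditions: K2CO3, MeOH/THF, rt
Reagents that add atoms: none
Why: Methoxide-induced protodesilylation of the alkynylsilane, which the aryl MOM ether and the tertiary triethylsilyl ether should survive.

**Ring C and endgame**

Step 11
Reactants: 3 2-iodo-3,5-bis(methoxymethoxy)phenol; 16 4-ethynyl-2-[(2E)-3,7-dimethyl-7-(triethylsilyloxy)oct-2-enyl]-1-(methoxymethoxy)benzene; 17 carbon monoxide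
Product: 20 2-[3-[(2E)-3,7-dimethyl-7-(triethylsilyloxy)oct-2-enyl]-4-(methoxymethoxy)phenyl]-5,7-bis(methoxymethoxy)chromen-4-one, via ortho-hydroxyaryl ynone 18 (not isolated), via diethylamino enaminone 19 (not isolated)
Conditions: PdCl2(PPh3)2 (5 mol %), CO (20 bar), Et2NH, 110 °C, autoclave
Reagents that add atoms: none
Why: Zerovalent palladium, formed in the flask from PdCl2(PPh3)2, inserts into the carbon–iodine bond of 3, CO inserts to give an aroylpalladium iodide, and the amine-deprotonated alkyne 16 is transferred to palladium so that reductive elimination forms C4a–C4 and C4–C3 in ynone 18. Diethylamine then adds to the ynone to give enaminone 19, and the ortho phenol oxygen attacks the amine-bearing carbon and expels diethylamine, which forms O1–C2. The closest known reaction type is the palladium-catalysed carbonylative Sonogashira coupling of ortho-iodophenols with terminal arylacetylenes with cyclisation to flavones in the same flask. Ring C closes in a 6-endo mode, formally a 6-endo-trig addition–elimination on the enaminone. No stereocentre is created, since the flavone is planar. The step needs CO insertion to outrun direct alkynylation and amine capture of the acyl complex, which CO pressure, the absence of copper and the electron-rich aryl group should secure, and it needs 6-endo to outrun 5-exo closure to an aurone, which is secured because in the enaminone only the amine-bearing β-carbon is electrophilic and within reach of the ortho hydroxyl.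

Step 12
Reactants: 20 2-[3-[(2E)-3,7-dimethyl-7-(triethylsilyloxy)oct-2-enyl]-4-(methoxymethoxy)phenyl]-5,7-bis(methoxymethoxy)chromen-4-one
Product: 22 (2S)-2-[3-[(2E)-3,7-dimethyl-7-(triethylsilyloxy)oct-2-enyl]-4-(methoxymethoxy)phenyl]-5,7-bis(methoxymethoxy)chroman-4-one, via silyl enol ether 21 (not isolated)
Conditions: Cu(OAc)2 (5 mol %), (S)-DTBM-SEGPHOS (5.5 mol %), (EtO)2MeSiH (2 equiv), toluene, 0 °C → rt; then aq. NH4Cl
Reagents that add atoms: none
Why: Enantioselective copper hydride conjugate reduction, a reaction type established for β,β-disubstituted cyclic enones and 2-substituted chromones, in which the bisphosphine-ligated copper hydride delivers hydride to the Re face of C2 of the planar flavone under ligand control and so sets 2S, the copper enolate is silylated to enol ether 21 so that neither 1,2-reduction nor enolate ring opening should follow, and the isolated side-chain alkene is no acceptor.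

Step 13
Reactants: 22 (2S)-2-[3-[(2E)-3,7-dimethyl-7-(triethylsilyloxy)oct-2-enyl]-4-(methoxymethoxy)phenyl]-5,7-bis(methoxymethoxy)chroman-4-one
Product: 23 (2S)-5,7-dihydroxy-2-[4-hydroxy-3-[(2E)-7-hydroxy-3,7-dimethyloct-2-enyl]phenyl]chroman-4-one
Conditions: conc. aq. HCl (to ca. 1 M), MeOH, rt → 40 °C
Reagents that add atoms: none
Why: Acid-catalysed methanolysis of the three MOM acetals and of the triethylsilyl ether (acetal exchange and Si–O solvolysis), in which no enolate is formed so that C2 should keep its configuration, the low temperature being chosen to spare the tertiary alcohol and the ortho-allylphenol.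

**Compound list**

1 | phloroglucinol (benzene-1,3,5-triol) | Oc1cc(O)cc(O)c1 | starting material
2 | 3,5-bis(methoxymethoxy)phenol | COCOc1cc(O)cc(OCOC)c1 | intermediate
3 | 2-iodo-3,5-bis(methoxymethoxy)phenol | COCOc1cc(O)c(I)c(OCOC)c1 | intermediate
4 | geranyl acetate, (2E)-3,7-dimethylocta-2,6-dienyl acetate | CC(C)=CCC/C(C)=C/COC(C)=O | starting material
5 | (2E)-7-hydroxy-3,7-dimethyloct-2-enyl acetate | C/C(=C\COC(C)=O)CCCC(C)(C)O | intermediate
6 | (2E)-3,7-dimethyl-7-(triethylsilyloxy)oct-2-enyl acetate | C/C(=C\COC(C)=O)CCCC(C)(C)O[Si](CC)(CC)CC | intermediate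
7 | (2E)-3,7-dimethyl-7-(triethylsilyloxy)oct-2-en-1-ol | C/C(=C\CO)CCCC(C)(C)O[Si](CC)(CC)CC | intermediate
8 | (2E)-1-bromo-3,7-dimethyl-7-(triethylsilyloxy)oct-2-ene | C/C(=C\CBr)CCCC(C)(C)O[Si](CC)(CC)CC | intermediate
9 | 2-bromo-4-iodophenol | Oc1ccc(I)cc1Br | starting material
10 | 2-bromo-4-iodo-1-(methoxymethoxy)benzene | COCOc1ccc(I)cc1Br | intermediate
11 | trimethylsilylacetylene | C#C[Si](C)(C)C | starting material
12 | {[3-bromo-4-(methoxymethoxy)phenyl]ethynyl}trimethylsilane | COCOc1ccc(C#C[Si](C)(C)C)cc1Br | intermediate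
13 | [2-(methoxymethoxy)-5-(trimethylsilylethynyl)phenyl]lithium (not isolated) | COCOc1ccc(C#C[Si](C)(C)C)cc1[Li] | intermediate
14 | [2-(methoxymethoxy)-5-(trimethylsilylethynyl)phenyl]copper (not isolated) | COCOc1ccc(C#C[Si](C)(C)C)cc1[Cu] | intermediate
15 | {[3-[(2E)-3,7-dimethyl-7-(triethylsilyloxy)oct-2-enyl]-4-(methoxymethoxy)phenyl]ethynyl}trimethylsilane | C/C(=C\Cc1cc(C#C[Si](C)(C)C)ccc1OCOC)CCCC(C)(C)O[Si](CC)(CC)CC | intermediate
16 | 4-ethynyl-2-[(2E)-3,7-dimethyl-7-(triethylsilyloxy)oct-2-enyl]-1-(methoxymethoxy)benzene | C/C(=C\Cc1cc(C#C)ccc1OCOC)CCCC(C)(C)O[Si](CC)(CC)CC | intermediate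
17 | carbon monoxide | [C-]#[O+] | starting material
18 | 3-[3-[(2E)-3,7-dimethyl-7-(triethylsilyloxy)oct-2-enyl]-4-(methoxymethoxy)phenyl]-1-[2-hydroxy-4,6-bis(methoxymethoxy)phenyl]prop-2-yn-1-one (not isolated) | C/C(=C\Cc1cc(C#CC(=O)c2c(O)cc(OCOC)cc2OCOC)ccc1OCOC)CCCC(C)(C)O[Si](CC)(CC)CC | intermediate
19 | (2E)-3-(diethylamino)-3-[3-[(2E)-3,7-dimethyl-7-(triethylsilyloxy)oct-2-enyl]-4-(methoxymethoxy)phenyl]-1-[2-hydroxy-4,6-bis(methoxymethoxy)phenyl]prop-2-en-1-one (not isolated; the push–pull alkene equilibrates) | C/C(=C\Cc1cc(/C(N(CC)CC)=C\C(=O)c2c(O)cc(OCOC)cc2OCOC)ccc1OCOC)CCCC(C)(C)O[Si](CC)(CC)CC | intermediate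
20 | 2-[3-[(2E)-3,7-dimethyl-7-(triethylsilyloxy)oct-2-enyl]-4-(methoxymethoxy)phenyl]-5,7-bis(methoxymethoxy)chromen-4-one (protected flavone) | C/C(=C\Cc1cc(-c2cc(=O)c3c(OCOC)cc(OCOC)cc3o2)ccc1OCOC)CCCC(C)(C)O[Si](CC)(CC)CC | intermediate
21 | (2S)-4-[diethoxy(methyl)silyloxy]-2-[3-[(2E)-3,7-dimethyl-7-(triethylsilyloxy)oct-2-enyl]-4-(methoxymethoxy)phenyl]-5,7-bis(methoxymethoxy)-2H-chromene (not isolated) | C/C(=C\Cc1cc([C@@H]2C=C(O[Si](C)(OCC)OCC)c3c(OCOC)cc(OCOC)cc3O2)ccc1OCOC)CCCC(C)(C)O[Si](CC)(CC)CC | intermediate
22 | (2S)-2-[3-[(2E)-3,7-dimethyl-7-(triethylsilyloxy)oct-2-enyl]-4-(methoxymethoxy)phenyl]-5,7-bis(methoxymethoxy)chroman-4-one (protected flavanone) | C/C(=C\Cc1cc([C@@H]2CC(=O)c3c(OCOC)cc(OCOC)cc3O2)ccc1OCOC)CCCC(C)(C)O[Si](CC)(CC)CC | intermediate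
23 | (2S)-5,7-dihydroxy-2-[4-hydroxy-3-[(2E)-7-hydroxy-3,7-dimethyloct-2-enyl]phenyl]chroman-4-one | C/C(=C\Cc1cc([C@@H]2CC(=O)c3c(O)cc(O)cc3O2)ccc1O)CCCC(C)(C)O | target

**Count**

Total: 13 steps. Longest linear sequence: 9 steps (steps 3, 4, 5, 6, 9, 10, 11, 12 and 13, from geranyl acetate).

**Steps most likely to fail**

Step 12. The ligated copper hydride may discriminate poorly between the faces of C2 at this hindered, electron-rich vinylogous ester, or the copper enolate may open ring C reversibly before it is silylated, which would erode the configuration. The fallback sets out from flavone 20 and comes back at 22. Flavone 20 would be reduced without stereocontrol by an achiral copper hydride (Cu(OAc)2, 1,2-bis(diphenylphosphino)benzene, (EtO)2MeSiH, toluene) to the racemic 4-silyloxy-2H-chromene F1, which aqueous NH4Cl would hydrolyse to the racemic protected flavanone F2. Kinetic resolution of F2 by asymmetric transfer hydrogenation (Cp*RhCl[(R,R)-TsDPEN] or its antipode, whichever reduces the 2R ketone faster, HCO2H/Et3N, EtOAc, rt, stopped near half conversion) would turn the 2R enantiomer into the cis-(2R,4R)-flavan-4-ol F3. F3 is removed by chromatography, and the unreacted 2S ketone is 22.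

Step 11. At the hindered, electron-rich aryl iodide the aroylpalladium complex may be captured by diethylamine, or direct alkynylation followed by closure onto the free phenol may outpace CO insertion. The fallback sets out from 3, 16 and 17 and comes back at 20. Iodophenol 3 would be acetylated (Ac2O, pyridine, CH2Cl2) to 2-iodo-3,5-bis(methoxymethoxy)phenyl acetate F4. Carbonylative Sonogashira coupling of F4 with alkyne 16 and CO 17 (PdCl2(PPh3)2, Et3N, THF, rt to 50 °C) would give the isolable 2-acetoxyaryl ynone F5. A tertiary amine cannot form an amide there, and the masked phenol cannot cyclise. In a separate flask Et2NH would remove the acetate from F5 by aminolysis and close ring C through 18 and 19 to flavone 20.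

Step 13. Protic acid may ionise the tertiary alcohol or protonate the side-chain alkene, leading to solvolysis or to ring closure onto the 4′-phenol before the slower 7- and 4′-MOM ethers are gone. The fallback sets out from 22 and comes back at 23. Buffered fluoride (HF·pyridine, pyridine, THF, 0 °C) would first remove the silyl ether to give the tris-MOM flavanone with the free tertiary alcohol F6. ZnBr2 and n-PrSH in CH2Cl2 at 0 °C would then cleave the three MOM ethers of F6 in an aprotic, thiol-assisted Lewis acid process within minutes to give 23. The C4 ketone, deactivated by the 5- and 7-oxygens, is not expected to form a thioketal.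

**Further compounds**

F1 | step 12 | racemic 4-[diethoxy(methyl)silyloxy]-2-[3-[(2E)-3,7-dimethyl-7-(triethylsilyloxy)oct-2-enyl]-4-(methoxymethoxy)phenyl]-5,7-bis(methoxymethoxy)-2H-chromene | C/C(=C\Cc1cc(C2C=C(O[Si](C)(OCC)OCC)c3c(OCOC)cc(OCOC)cc3O2)ccc1OCOC)CCCC(C)(C)O[Si](CC)(CC)CC
F2 | step 12 | racemic 2-[3-[(2E)-3,7-dimethyl-7-(triethylsilyloxy)oct-2-enyl]-4-(methoxymethoxy)phenyl]-5,7-bis(methoxymethoxy)chroman-4-one | C/C(=C\Cc1cc(C2CC(=O)c3c(OCOC)cc(OCOC)cc3O2)ccc1OCOC)CCCC(C)(C)O[Si](CC)(CC)CC
F3 | step 12 | (2R,4R)-2-[3-[(2E)-3,7-dimethyl-7-(triethylsilyloxy)oct-2-enyl]-4-(methoxymethoxy)phenyl]-5,7-bis(methoxymethoxy)chroman-4-ol | C/C(=C\Cc1cc([C@H]2C[C@@H](O)c3c(OCOC)cc(OCOC)cc3O2)ccc1OCOC)CCCC(C)(C)O[Si](CC)(CC)CC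
F4 | step 11 | 2-iodo-3,5-bis(methoxymethoxy)phenyl acetate | COCOc1cc(OC(C)=O)c(I)c(OCOC)c1
F5 | step 11 | 2-[3-[3-[(2E)-3,7-dimethyl-7-(triethylsilyloxy)oct-2-enyl]-4-(methoxymethoxy)phenyl]prop-2-ynoyl]-3,5-bis(methoxymethoxy)phenyl acetate | C/C(=C\Cc1cc(C#CC(=O)c2c(OC(C)=O)cc(OCOC)cc2OCOC)ccc1OCOC)CCCC(C)(C)O[Si](CC)(CC)CC
F6 | step 13 | (2S)-2-[3-[(2E)-7-hydroxy-3,7-dimethyloct-2-enyl]-4-(methoxymethoxy)phenyl]-5,7-bis(methoxymethoxy)chroman-4-one | C/C(=C\Cc1cc([C@@H]2CC(=O)c3c(OCOC)cc(OCOC)cc3O2)ccc1OCOC)CCCC(C)(C)O
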